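Ring A (C5–C10, eremophilane numbering), a 4,4-disubstituted cyclohexa-2,5-dienone, is cut at C7, the one ring-A carbon that bears the side chain. Without C7 a bicyclic cyclopentenone (C5, C6, C8, C9, C10) remains, which a Pauson–Khand reaction folds from an acyclic 1,7-enyne with C1, C3 and C4 already set. The key step exploits the α-substituted enone C6=C7–C8=O. Dibromocarbene is inserted between C6 and C8 of the derived 2-silyloxycyclopentadiene. In one operation this enlarges the five-membered ring to ring A, restores the C8 ketone, creates C6=C7 and leaves bromine on C7. Isopropenyl coupling and cobalt-catalysed hydroperoxidation at C11 finish the route.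

Key step: step 9

Remark on the chemistry:
- Eremophilane numbering is used throughout: C1 carbinol, C2 methylene, C3 ester-bearing carbon, C4 CH–CH3, C5 quaternary carbon, C6 =CH, C7 side-chain carbon, C8 C=O, C9 =CH, C10 sp2 ring-fusion carbon, C11–C13 side chain.
- Ring A is C5–C10. Ring B is C1–C5 plus C10.
- The SMILES is read as 1R,3S,4R,5R. The C1 oxygen, C3 oxygen, C4 methyl and C5 methyl all lie on one face (called β; the other face is α).
- The ester is read as the (Z)-2-methylbut-2-enoate (angelate).

Step 1
Reactants: 1 3-(trimethylsilyl)prop-2-ynal; 2 allylboronic acid pinacol ester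
Product: 3 (R)-1-(trimethylsilyl)hex-5-en-1-yn-3-ol
Conditions: (R)-TRIP [(R)-3,3'-bis(2,4,6-triisopropylphenyl)-1,1'-binaphthyl-2,2'-diyl hydrogen phosphate] (5 mol %), 4 Å MS, toluene, −30 °C; aqueous work-up
Reagents that add atoms: none
Why: Chiral-phosphoric-acid-catalysed asymmetric allylboration through a closed chair transition state, in which the (R)-catalyst, hydrogen-bonded to a boronate oxygen and the formyl hydrogen, should direct the allyl group to the re face of the ynal and so set C1 as R.

Step 2
Reactants: 3 (R)-1-(trimethylsilyl)hex-5-en-1-yn-3-ol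
Product: 4 (R)-3-(tert-butyldimethylsilyloxy)-1-(trimethylsilyl)hex-5-en-1-yne
Conditions: TBSCl, imidazole, DMF, rt
Reagents that add atoms: tert-butyldimethylsilyl chloride, CC(C)(C)[Si](C)(C)Cl
Why: Standard imidazole-promoted O-silylation of a secondary propargylic alcohol, which leaves C1 untouched and masks it for all steps up to step 11.

Step 3
Reactants: 4 (R)-3-(tert-butyldimethylsilyloxy)-1-(trimethylsilyl)hex-5-en-1-yne
Product: 5 (R)-3-(tert-butyldimethylsilyloxy)-5-(trimethylsilyl)pent-4-ynal
Conditions: O3, CH2Cl2, −78 °C; then PPh3, −78 °C to rt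
Reagents that add atoms: ozone, [O-][O+]=O
Why: Ozonolysis with reductive work-up cleaves the terminal alkene, while the silyl-capped alkyne reacts far more slowly, and the neutral work-up avoids β-elimination of the silyloxy group.

Step 4
Reactants: 6 (E)-2-methylbut-2-en-1-ol (tiglyl alcohol)
Product: 7 (E)-2-methylbut-2-en-1-ylboronic acid pinacol ester (tiglyl-Bpin)
Conditions: B2pin2, [Pd(MeCN)4](BF4)2 (5 mol %), DMSO/MeOH, rt
Reagents that add atoms: bis(pinacolato)diboron, CC1(C)OB(OC1(C)C)B1OC(C)(C)C(C)(C)O1
Why: Palladium-catalysed borylation of an allylic alcohol through the syn η3-allyl palladium intermediate, which places boron on the unsubstituted terminus and keeps the E geometry (vinylic CH3 trans to CH2B) that step 5 needs.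

Step 5
Reactants: 5 (R)-3-(tert-butyldimethylsilyloxy)-5-(trimethylsilyl)pent-4-ynal; 7 tiglyl-Bpin
Product: 8 (3R,5S,6R)-3-(tert-butyldimethylsilyloxy)-6,7-dimethyl-1-(trimethylsilyl)oct-7-en-1-yn-5-ol
Conditions: (R)-TRIP (10 mol %), 4 Å MS, toluene, −30 to 0 °C; aqueous work-up
Reagents that add atoms: none
Why: Catalytic asymmetric crotylboration-type addition through a closed chair, in which the E geometry of 7 becomes the anti C3–O/C4–CH3 relation and the (R)-catalyst directs attack to the re face of 5 (C3 S, C4 R, 1,3-syn to C1), any minor diastereomer being removable by chromatography.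

Step 6
Reactants: 8 (3R,5S,6R)-3-(tert-butyldimethylsilyloxy)-6,7-dimethyl-1-(trimethylsilyl)oct-7-en-1-yn-5-ol; 9 angelic acid [(Z)-2-methylbut-2-enoic acid]
Product: 11 (3R,5S,6R)-3-(tert-butyldimethylsilyloxy)-6,7-dimethyl-1-(trimethylsilyl)oct-7-en-1-yn-5-yl (Z)-2-methylbut-2-enoate, via mixed anhydride 10 (not isolated)
Conditions: 9, 2,4,6-trichlorobenzoyl chloride, Et3N, toluene, rt; then 8, toluene, 80 °C (no DMAP)
Reagents that add atoms: 2,4,6-trichlorobenzoyl chloride, O=C(Cl)c1c(Cl)cc(Cl)cc1Cl (its atoms stay only in 10)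
Why: Yamaguchi-type mixed-anhydride esterification in which the unhindered acyclic alcohol attacks the angeloyl carbonyl of 10, and leaving out nucleophilic catalysts avoids the addition–elimination path that would turn the Z ester into the E (tiglate) ester.

Step 7
Reactants: 11 enyne angelate
Product: 12 (4R,6S,7R,7aR)-4-(tert-butyldimethylsilyloxy)-7,7a-dimethyl-2-oxo-3-(trimethylsilyl)-2,4,5,6,7,7a-hexahydro-1H-inden-6-yl (Z)-2-methylbut-2-enoate
Conditions: Co2(CO)8 (20 mol %), tetramethylthiourea (60 mol %), CO (1 atm), toluene, 70 °C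
Reagents that add atoms: carbon monoxide, [C-]#[O+]
Why: Intramolecular Pauson–Khand [2+2+1] reaction forming C10–C5, C6–C8 and C8–C9, in which the chair-like cobaltacycle keeps the C4 methyl equatorial with C4–H eclipsing the alkene and turns C1–OTBS axial to escape allylic 1,3-strain with the C9 trimethylsilyl group, so that the C5 methyl should end up cis to the C4 methyl and to both oxygens.

Step 8
Reactants: 12 bicyclic cyclopentenone
Product: 13 2-silyloxycyclopentadiene (C8 tert-butyldimethylsilyl dienol ether of 12 with C6=C8 and C9=C10 double bonds and ring B unchanged)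
Conditions: TBSOTf, Et3N, CH2Cl2, 0 °C
Reagents that add atoms: tert-butyldimethylsilyl trifluoromethanesulfonate, CC(C)(C)[Si](C)(C)OS(=O)(=O)C(F)(F)F
Why: Soft enolisation (O-silylation, then amine deprotonation) removes a C6 proton, because the only γ-hydrogen, the equatorial C1–H, lies in the enone plane and cannot overlap with the π system; the quaternary C5 then locks the diene against 1,5-hydrogen shifts and the ester is untouched.

Step 9
Reactants: 13 2-silyloxycyclopentadiene
Product: 15 3β-angeloyloxy-7-bromo-1β-(tert-butyldimethylsilyloxy)-9-(trimethylsilyl)-11,12,13-trinoreremophila-6,9-dien-8-one, via dibromocyclopropane 14 (not isolated)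
Conditions: CHBr3, KOtBu (excess), pentane, −20 °C to rt
Reagents that add atoms: bromoform, BrC(Br)Br
Why: Potassium tert-butoxide converts bromoform into dibromocarbene, which adds in a concerted [2+1] cheletropic step to the C6=C8 silyl enol ether of 13 to give the 6,6-dibromobicyclo[3.1.0]hexene 14; loss of the endo bromide is concerted with disrotatory two-electron electrocyclic opening of the C6–C8 bond, pushed by the C8 silyloxy group, and the O-silylated cyclohexadienyl cation is desilylated by tert-butoxide to dienone 15. The closest known reaction type is the dihalocarbene ring expansion of cyclic silyl enol ethers and 2-silyloxydienes to α-halo enones, the carbocyclic relative of the Ciamician–Dennstedt rearrangement. The only ring closed is the transient cyclopropane ([2+1] addition); ring A is not closed by a new bond but appears when the zero-atom bridge C6–C8 breaks, so that the five ring atoms C5, C6, C8, C9, C10 and the inserted C7 make up the six-membered ring. No lasting stereocentre is created: C6 and C8 of 14 (carbene expected on the α face, anti to the C5 methyl) become sp2 again, and C1, C3, C4 and C5 are spectators. The step needs site selectivity among four C=C bonds, secured because C6=C8 is the only donor-substituted alkene, C9=C10 is tetrasubstituted and shielded by the C9 trimethylsilyl group, the angelate is electron-poor, and the product dienone is too electron-poor for a second addition. Low temperature and excess base should keep the cation from the dienone–phenol methyl shift.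

Step 10
Reactants: 15 7-bromo dienone; 16 isopropenylboronic acid pinacol ester
Product: 17 3β-angeloyloxy-1β-(tert-butyldimethylsilyloxy)-9-(trimethylsilyl)eremophila-6,9,11-trien-8-one
Conditions: Pd(PPh3)4 (5 mol %), K2CO3, THF/H2O, 60 °C
Reagents that add atoms: none
Why: Suzuki–Miyaura coupling, in which zerovalent palladium inserts readily into the activated C7–Br bond of the α-bromo enone and transfers the isopropenyl group (C11–C13) without touching any stereocentre.

Step 11
Reactants: 17 silylated trienone
Product: 18 3β-angeloyloxy-1β-hydroxyeremophila-6,9,11-trien-8-one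
Conditions: TBAF, AcOH (1:1), THF, 0 °C to rt
Reagents that add atoms: none
Why: Fluoride-mediated desilylation cleaves the C1 silyl ether and protodesilylates the α-silyl enone at C9 (the carbanion character at C9 is stabilised by the adjacent carbonyl), while the acetic acid buffer suppresses the 1,3-acyl shift of the angelate to the C1 oxygen and Z to E isomerisation; all silicon is removed before any peroxide is present.

Step 12
Reactants: 18 3β-angeloyloxy-1β-hydroxyeremophila-6,9,11-trien-8-one
Product: 20 3β-angeloyloxy-1β-hydroxy-11-hydroperoxyeremophila-6,9-dien-8-one (target), via silyl peroxide 19 (not isolated)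
Conditions: Co(thd)2 [bis(2,2,6,6-tetramethylheptane-3,5-dionato)cobalt] (10 mol %), Et3SiH, O2 (1 atm), 1,2-dichloroethane, rt; then PPTS (cat.), MeOH, 0 °C
Reagents that add atoms: dioxygen, O=O; triethylsilane, CC[SiH](CC)CC (silicon stays only in 19)
Why: Mukaiyama–Isayama hydroperoxysilylation, in which a cobalt hydride transfers a hydrogen atom to the terminal CH2 of the isopropenyl group (the only unhindered, electron-rich 1,1-disubstituted alkene), the tertiary allylic radical is trapped by O2 at C11 rather than at the neopentyl C6 so that ring A stays cross-conjugated, and mild methanolysis frees the hydroperoxide without creating a stereocentre.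

Compound list
1 | 3-(trimethylsilyl)prop-2-ynal | C[Si](C)(C)C#CC=O | starting material
2 | allylboronic acid pinacol ester | C=CCB1OC(C)(C)C(C)(C)O1 | starting material
3 | (R)-1-(trimethylsilyl)hex-5-en-1-yn-3-ol | C=CC[C@@H](O)C#C[Si](C)(C)C | intermediate
4 | (R)-3-(tert-butyldimethylsilyloxy)-1-(trimethylsilyl)hex-5-en-1-yne | C=CC[C@@H](O[Si](C)(C)C(C)(C)C)C#C[Si](C)(C)C | intermediate
5 | (R)-3-(tert-butyldimethylsilyloxy)-5-(trimethylsilyl)pent-4-ynal | O=CC[C@@H](O[Si](C)(C)C(C)(C)C)C#C[Si](C)(C)C | intermediate
6 | (E)-2-methylbut-2-en-1-ol (tiglyl alcohol) | C/C=C(\C)CO | starting material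
7 | (E)-2-methylbut-2-en-1-ylboronic acid pinacol ester | C/C=C(\C)CB1OC(C)(C)C(C)(C)O1 | intermediate
8 | (3R,5S,6R)-3-(tert-butyldimethylsilyloxy)-6,7-dimethyl-1-(trimethylsilyl)oct-7-en-1-yn-5-ol | O[C@@H](C[C@@H](O[Si](C)(C)C(C)(C)C)C#C[Si](C)(C)C)[C@H](C)C(C)=C | intermediate
9 | angelic acid, (Z)-2-methylbut-2-enoic acid | C/C=C(/C)C(=O)O | starting material
10 | angelic 2,4,6-trichlorobenzoic mixed anhydride | C/C=C(/C)C(=O)OC(=O)c1c(Cl)cc(Cl)cc1Cl | intermediate
11 | enyne angelate, (3R,5S,6R)-3-(tert-butyldimethylsilyloxy)-6,7-dimethyl-1-(trimethylsilyl)oct-7-en-1-yn-5-yl (Z)-2-methylbut-2-enoate | C/C=C(/C)C(=O)O[C@@H](C[C@@H](O[Si](C)(C)C(C)(C)C)C#C[Si](C)(C)C)[C@H](C)C(C)=C | intermediate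
12 | bicyclic cyclopentenone, (4R,6S,7R,7aR)-4-(tert-butyldimethylsilyloxy)-7,7a-dimethyl-2-oxo-3-(trimethylsilyl)-2,4,5,6,7,7a-hexahydro-1H-inden-6-yl (Z)-2-methylbut-2-enoate | C/C=C(/C)C(=O)O[C@H]1C[C@@H](O[Si](C)(C)C(C)(C)C)C2=C([Si](C)(C)C)C(=O)C[C@]2(C)[C@H]1C | intermediate
13 | 2-silyloxycyclopentadiene, C8 tert-butyldimethylsilyl dienol ether of 12 (C6=C8, C9=C10) | C/C=C(/C)C(=O)O[C@H]1C[C@@H](O[Si](C)(C)C(C)(C)C)C2=C([Si](C)(C)C)C(O[Si](C)(C)C(C)(C)C)=C[C@]2(C)[C@H]1C | intermediate
14 | dibromocyclopropane, 13 with CBr2 (C7) bridging C6 and C8 on the α face | C/C=C(/C)C(=O)O[C@H]1C[C@@H](O[Si](C)(C)C(C)(C)C)C2=C([Si](C)(C)C)[C@]3(O[Si](C)(C)C(C)(C)C)C(Br)(Br)[C@@H]3[C@]2(C)[C@H]1C | intermediate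
15 | 3β-angeloyloxy-7-bromo-1β-(tert-butyldimethylsilyloxy)-9-(trimethylsilyl)-11,12,13-trinoreremophila-6,9-dien-8-one | C/C=C(/C)C(=O)O[C@H]1C[C@@H](O[Si](C)(C)C(C)(C)C)C2=C([Si](C)(C)C)C(=O)C(Br)=C[C@]2(C)[C@H]1C | intermediate
16 | isopropenylboronic acid pinacol ester | C=C(C)B1OC(C)(C)C(C)(C)O1 | starting material
17 | 3β-angeloyloxy-1β-(tert-butyldimethylsilyloxy)-9-(trimethylsilyl)eremophila-6,9,11-trien-8-one | C/C=C(/C)C(=O)O[C@H]1C[C@@H](O[Si](C)(C)C(C)(C)C)C2=C([Si](C)(C)C)C(=O)C(C(C)=C)=C[C@]2(C)[C@H]1C | intermediate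
18 | 3β-angeloyloxy-1β-hydroxyeremophila-6,9,11-trien-8-one | C/C=C(/C)C(=O)O[C@H]1C[C@@H](O)C2=CC(=O)C(C(C)=C)=C[C@]2(C)[C@H]1C | intermediate
19 | 3β-angeloyloxy-1β-hydroxy-11-(triethylsilylperoxy)eremophila-6,9-dien-8-one | C/C=C(/C)C(=O)O[C@H]1C[C@@H](O)C2=CC(=O)C(C(C)(C)OO[Si](CC)(CC)CC)=C[C@]2(C)[C@H]1C | intermediate
20 | 3β-angeloyloxy-1β-hydroxy-11-hydroperoxyeremophila-6,9-dien-8-one (1R,3S,4R,5R) | C/C=C(/C)C(=O)O[C@H]1C[C@@H](O)C2=CC(=O)C(C(C)(C)OO)=C[C@]2(C)[C@H]1C | target

Total step count: 12. Longest linear sequence: 11 (steps 1–3 and 5–12; step 4 is a one-step side branch).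

Steps most likely to fail

Step 7. Insertion of the 1,1-disubstituted alkene into the cobalt–alkyne complex may be slow. Facial selectivity may also erode, because the productive chair carries the C1 oxygen, the C3 ester and the nascent C5 methyl all axial on one face. The fallback sets out from 8 and comes back to the route at 12. It reverses the order of esterification and annulation. The group forced axial at C3 is then a small hydroxyl that can hydrogen-bond to the C1 oxygen instead of a bulky ester. Alcohol 8 would be cyclised (Co2(CO)8, tetramethylthiourea, CO, toluene, 70 °C) to the hydroxy cyclopentenone F1. This would then be acylated with mixed anhydride 10 (toluene, 80 °C) to give 12.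

Step 12. The allyl radical may capture oxygen at C6 instead of C11. Hydrogen-atom transfer to the dienone or to the angelate may also compete. The fallback sets out from 18 and comes back at 20. It replaces the radical oxygenation by a pericyclic one. Chromium-catalysed 1,4-hydrogenation of the s-cis-capable diene C6=C7–C11=C12 ((η6-naphthalene)Cr(CO)3, H2, THF, rt) should give 3β-angeloyloxy-1β-hydroxyeremophila-7(11),9-dien-8-one F2. A Schenck ene reaction follows (O2, tetraphenylporphyrin, visible light, CH2Cl2, 0 °C). It should take the hydrogen from C6, the group geminal to the carbonyl on C7, place oxygen on C11 and move the double bond to C6=C7, giving 20 directly.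

Step 9. Carbene addition at the neopentyl C6 may be too slow, so that the carbene is lost to side reactions. The O-silylated cation may also undergo the dienone–phenol shift, or the base may attack the ester. The fallback sets out from 13 and comes back at 17. It keeps the one-carbon enlargement of the five-membered ring but does it by a radical opening.
- Furukawa-modified Simmons–Smith cyclopropanation (Et2Zn, CH2I2, CH2Cl2, 0 °C) of the enol ether double bond should give the siloxycyclopropane F3.
- Oxidative ring expansion with FeCl3 in DMF cleaves the C6–C8 bond and should deliver the 6α-chloro ketone F4.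
- NaOAc in MeOH eliminates HCl to the 7-unsubstituted dienone F5.
- α-Iodination (I2, pyridine, CH2Cl2) can occur only at C7, because C9 is blocked by silicon, and should give the 7-iodo dienone F6.
- Suzuki–Miyaura coupling of F6 with 16 under the conditions of step 10 gives 17.

Further compounds
F1 | step 7 | (4R,6S,7R,7aR)-4-(tert-butyldimethylsilyloxy)-6-hydroxy-7,7a-dimethyl-3-(trimethylsilyl)-1,4,5,6,7,7a-hexahydro-2H-inden-2-one | O[C@H]1C[C@@H](O[Si](C)(C)C(C)(C)C)C2=C([Si](C)(C)C)C(=O)C[C@]2(C)[C@H]1C
F2 | step 12 | 3β-angeloyloxy-1β-hydroxyeremophila-7(11),9-dien-8-one | C/C=C(/C)C(=O)O[C@H]1C[C@@H](O)C2=CC(=O)C(=C(C)C)C[C@]2(C)[C@H]1C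
F3 | step 9 | siloxycyclopropane, 13 with CH2 (C7) bridging C6 and C8 on the α face | C/C=C(/C)C(=O)O[C@H]1C[C@@H](O[Si](C)(C)C(C)(C)C)C2=C([Si](C)(C)C)[C@]3(O[Si](C)(C)C(C)(C)C)C[C@@H]3[C@]2(C)[C@H]1C
F4 | step 9 | 3β-angeloyloxy-6α-chloro-1β-(tert-butyldimethylsilyloxy)-9-(trimethylsilyl)-11,12,13-trinoreremophil-9-en-8-one | C/C=C(/C)C(=O)O[C@H]1C[C@@H](O[Si](C)(C)C(C)(C)C)C2=C([Si](C)(C)C)C(=O)C[C@H](Cl)[C@]2(C)[C@H]1C
F5 | step 9 | 3β-angeloyloxy-1β-(tert-butyldimethylsilyloxy)-9-(trimethylsilyl)-11,12,13-trinoreremophila-6,9-dien-8-one | C/C=C(/C)C(=O)O[C@H]1C[C@@H](O[Si](C)(C)C(C)(C)C)C2=C([Si](C)(C)C)C(=O)C=C[C@]2(C)[C@H]1C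
F6 | step 9 | 3β-angeloyloxy-7-iodo-1β-(tert-butyldimethylsilyloxy)-9-(trimethylsilyl)-11,12,13-trinoreremophila-6,9-dien-8-one | C/C=C(/C)C(=O)O[C@H]1C[C@@H](O[Si](C)(C)C(C)(C)C)C2=C([Si](C)(C)C)C(=O)C(I)=C[C@]2(C)[C@H]1C
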